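The constants used here are invented; the rest is arithmetic.

The target stands two steps behind intermediate A, and here we want the amount of intermediate A itself in a closed flask and in a tank, each fed the same substrate.

    substrate → intermediate A (k1 = 0.017 /s)
    intermediate A → intermediate B (k2 = 0.019 /s)
    intermediate B ⇌ target (K3 = 25, k3 = 0.0019 /s)
    substrate → decomposition product (k4 = 5.0 × 10⁻⁶ /s)

in all of them: substrate 1.2 M
- larch: time 1.0 min; a closed flask charged with all of it at once and left for 1.0 min
- elm: a single well-mixed tank run continuously and read at steady state, 1.0 min in it on average

1. the set-up with the highest amount of intermediate A at the outlet or at the end, in percent of the substrate put in ("none" if the first two lie within 2 percentage points) (larch / elm / none)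
2. amount of intermediate A at the outlet or at the end, in percent of the substrate put in, larch
3. amount of intermediate A at the outlet or at the end, in percent of the substrate put in, elm

We work with the fraction left and not with the fraction made, and we drop decomposition from the reckoning because its constant is far smaller than that of the first step. In larch, the closed flask, a first-order step leaves the exponential of minus its constant times the time, so 36.1% of the substrate remains. If the two constants of the chain were equal, a portion that turned into intermediate A at any moment would have one fraction left as substrate up to that moment and another as intermediate A after it, and the product of the two would be the same whatever the moment: the exponential of minus the constant times the whole time. Taking their mean therefore gives the amount as the first constant times the time times that fraction, which is 34.6%, and we commit to this.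

In elm, with its 1.0 min on average (the mean residence time), a step leaves one part in one plus its constant times that time. The substrate keeps 49.5%, and the intermediate A formed keeps 46.7%, which makes 23.6%.

The weak link is the mean constant in larch. Reforged, intermediate A is the fraction of substrate left minus the fraction 32.0% that the second constant leaves, a gap of 4.08%, times the chain multiplier, the first constant over the difference of the two constants, here 8.50. That gives 34.7%, and larch leads by 11 percentage points, which is more than the margin.

The forecast names larch, with 34.7% (34% to 35.3%) in larch and 23.6% (23.1% to 24.1%) in elm: “the closed flask wins by about 11 points”.

The flask gives larch, with 34.7% in larch and 23.6% in elm. With the turning of intermediate A into intermediate B struck out, larch holds 63.9% of intermediate A. Left for 10.0 min, larch has a gap of 0.00260% between the two fractions left, the multiplier 8.50 turns that into 0.0221%, and the run stands at 0.0220%.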